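Cutting the target at the depside ester leaves the main task of assembling ring A from acyclic pieces. Ring A bears oxygen at C2 and C4, the acyl carbon on C1 and pentyl on C6. This is the pattern of a 2,4-dioxo-6-pentylcyclohexane-1-carboxylate lying two hydrogens above the arene. In one base-mediated operation a malonate carbon (future C1) is joined to the enone β-carbon (C6) and the ketone methyl (C3) to a malonate carbonyl (C2). This closes the carbocycle with all four substituents in place. The precursors are (E)-non-3-en-2-one and dimethyl malonate. Ring B enters as a formyl-masked acid whose 4-OH is acylated, and its aldehyde is oxidized last.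

Key step: step 1

Remark on the chemistry: the target has no stereocentre. The cyclohexanedione from the key step is drawn as its trans diketo tautomer although it should exist largely as an enol, and its two racemic centres vanish on aromatization.

Step 1
Reactants: 1 (E)-non-3-en-2-one; 2 dimethyl malonate
Product: 4 methyl trans-2,4-dioxo-6-pentylcyclohexane-1-carboxylate (racemic), via Michael adduct 3 (not isolated)
Conditions: NaOMe (1.1 equiv), MeOH, 0 °C to reflux; then aq. HCl, 0 °C
Reagents that add atoms: none
Why: Methoxide deprotonates 2, and the soft malonate anion adds 1,4 to the β-carbon (C4) of 1, which makes the ring A C1–C6 bond and gives keto diester 3. Proton transfer then exposes the terminal methyl-ketone enolate, whose carbon attacks one of the two equivalent ester carbonyls and expels methoxide, making C2–C3; this ring closure is a 6-(enolendo)-exo-trig acyl substitution. The sequence is the known tandem Michael addition/intramolecular Claisen (Dieckmann-type) annulation of malonates with β-alkyl enones to 4-carboalkoxy-5-alkylcyclohexane-1,3-diones. C6 is created without any chiral bias and is therefore racemic, while C1 stays acidic and equilibrates under the basic conditions to the diequatorial trans arrangement of ester and pentyl (thermodynamic control); both centres disappear in step 2. The selectivities needed are 1,4- over 1,2-addition, secured by the stabilized nucleophile under reversible conditions, and closure through the methyl rather than the internal methylene enolate, secured because the latter could only form a strained four-membered ring. Final deprotonation of the acidic β-diketone by methoxide is effectively irreversible and pulls all preceding equilibria to product.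

Step 2
Reactants: 4 methyl trans-2,4-dioxo-6-pentylcyclohexane-1-carboxylate
Product: 6 methyl 2,4-dihydroxy-6-pentylbenzoate (methyl olivetolate), via bromo enol 5 (not isolated)
Conditions: Br2 (1.0 equiv), DMF, 0 °C; then 80 °C
Reagents that add atoms: none
Why: Halogenation–dehydrohalogenation aromatization: the enolized 1,3-dione is brominated at C3 at 0 °C, and on warming 5 should lose HBr in a 1,4-sense and tautomerize to the resorcylate, which erases both stereocentres, while the single equivalent of Br2 is consumed before the electron-rich arene exists.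

Step 3
Reactants: 6 methyl 2,4-dihydroxy-6-pentylbenzoate
Product: 7 methyl 2,4-dimethoxy-6-pentylbenzoate
Conditions: MeI (3 equiv), K2CO3 (3 equiv), acetone, reflux
Reagents that add atoms: iodomethane, CI
Why: Williamson ether synthesis: carbonate ionizes both phenols, and excess MeI at reflux should also capture the slower, ester-chelated C2 phenoxide while the methyl ester stays untouched.

Step 4
Reactants: 7 methyl 2,4-dimethoxy-6-pentylbenzoate
Product: 8 2,4-dimethoxy-6-pentylbenzoic acid
Conditions: KOH, DMSO/H2O, 100 °C; then cold aq. HCl
Reagents that add atoms: potassium hydroxide, [K+].[OH-]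
Why: Saponification (BAc2 ester hydrolysis): poorly solvated hydroxide in hot aqueous DMSO should overcome the shielding by the two ortho substituents, the aryl methyl ethers are inert to base, and cold acidification guards against protodecarboxylation.

Step 5
Reactants: 9 5-propylresorcinol (divarinol)
Product: 11 2,4-dihydroxy-6-propylbenzaldehyde, via aryl iminium chloride 10 (not isolated)
Conditions: POCl3 (1.5 equiv), DMF, 0 °C to rt; then ice-water
Reagents that add atoms: N,N-dimethylformamide, CN(C)C=O; water, O
Why: Vilsmeier–Haack formylation: the chloroiminium ion made from DMF and POCl3 attacks the ring carbon that is para to one hydroxyl and ortho to the other, the electronically preferred site of 5-alkylresorcinols, the cationic iminium 10 blocks a second attack, and water then releases the aldehyde.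

Step 6
Reactants: 8 2,4-dimethoxy-6-pentylbenzoic acid; 11 2,4-dihydroxy-6-propylbenzaldehyde
Product: 13 4-formyl-3-hydroxy-5-propylphenyl 2,4-dimethoxy-6-pentylbenzoate, via acid chloride 12 (not isolated)
Conditions: (COCl)2, DMF (cat.), CH2Cl2, 0 °C to rt, evaporate; then 11, Et3N, DMAP (cat.), CH2Cl2, 0 °C to rt
Reagents that add atoms: none
Why: Acid chloride formation followed by base-mediated O-acylation (nucleophilic acyl substitution with DMAP catalysis): the 4-OH, para to the formyl group, is the more acidic and open phenol, whereas the 2-OH is tied up in a hydrogen bond to the aldehyde oxygen, so one equivalent of the bulky 12 should react at O4 only.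

Step 7
Reactants: 13 4-formyl-3-hydroxy-5-propylphenyl 2,4-dimethoxy-6-pentylbenzoate
Product: 14 4-formyl-3-methoxy-5-propylphenyl 2,4-dimethoxy-6-pentylbenzoate
Conditions: MeI, K2CO3, dry DMF, rt
Reagents that add atoms: iodomethane, CI
Why: Williamson ether synthesis under mild anhydrous conditions: the salicylaldehyde-type phenoxide is methylated by MeI, while the depside carbonyl, shielded by its ortho methoxy and pentyl groups, should resist attack by carbonate or phenoxide.

Step 8
Reactants: 14 4-formyl-3-methoxy-5-propylphenyl 2,4-dimethoxy-6-pentylbenzoate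
Product: 15 4-[(2,4-dimethoxy-6-pentylbenzoyl)oxy]-2-methoxy-6-propylbenzoic acid (target)
Conditions: NaClO2, NaH2PO4, 2-methylbut-2-ene (excess), t-BuOH/THF/H2O, 0 °C to rt
Reagents that add atoms: sodium chlorite, [Na+].[O-]Cl=O
Why: Pinnick oxidation: chlorous acid adds to the formyl group and the adduct fragments to the carboxylic acid and HOCl in a weakly acidic buffer in which the aryl ester and the ethers are stable, and the excess alkene traps HOCl before it can chlorinate the dimethoxy ring A.

Compound list
1 | (E)-non-3-en-2-one | CCCCC/C=C/C(C)=O | starting material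
2 | dimethyl malonate | COC(=O)CC(=O)OC | starting material
3 | dimethyl 2-(2-oxononan-4-yl)propanedioate (racemic, R enantiomer drawn) | CCCCC[C@@H](C(C(=O)OC)C(=O)OC)CC(C)=O | intermediate
4 | methyl trans-2,4-dioxo-6-pentylcyclohexane-1-carboxylate (racemic, 1S,6R enantiomer drawn) | CCCCC[C@@H]1CC(=O)CC(=O)[C@H]1C(=O)OC | intermediate
5 | methyl trans-3-bromo-2-hydroxy-4-oxo-6-pentylcyclohex-2-ene-1-carboxylate (racemic, one enantiomer drawn) | CCCCC[C@@H]1CC(=O)C(Br)=C(O)[C@H]1C(=O)OC | intermediate
6 | methyl 2,4-dihydroxy-6-pentylbenzoate | CCCCCc1cc(O)cc(O)c1C(=O)OC | intermediate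
7 | methyl 2,4-dimethoxy-6-pentylbenzoate | CCCCCc1cc(OC)cc(OC)c1C(=O)OC | intermediate
8 | 2,4-dimethoxy-6-pentylbenzoic acid | CCCCCc1cc(OC)cc(OC)c1C(=O)O | intermediate
9 | 5-propylresorcinol (divarinol) | CCCc1cc(O)cc(O)c1 | starting material
10 | N-[(2,4-dihydroxy-6-propylphenyl)methylidene]-N-methylmethanaminium chloride | C[N+](C)=Cc1c(O)cc(O)cc1CCC.[Cl-] | intermediate
11 | 2,4-dihydroxy-6-propylbenzaldehyde | CCCc1cc(O)cc(O)c1C=O | intermediate
12 | 2,4-dimethoxy-6-pentylbenzoyl chloride | CCCCCc1cc(OC)cc(OC)c1C(=O)Cl | intermediate
13 | 4-formyl-3-hydroxy-5-propylphenyl 2,4-dimethoxy-6-pentylbenzoate | CCCCCc1cc(OC)cc(OC)c1C(=O)Oc1cc(CCC)c(C=O)c(O)c1 | intermediate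
14 | 4-formyl-3-methoxy-5-propylphenyl 2,4-dimethoxy-6-pentylbenzoate | CCCCCc1cc(OC)cc(OC)c1C(=O)Oc1cc(CCC)c(C=O)c(OC)c1 | intermediate
15 | 4-[(2,4-dimethoxy-6-pentylbenzoyl)oxy]-2-methoxy-6-propylbenzoic acid | CCCCCc1cc(OC)cc(OC)c1C(=O)Oc1cc(CCC)c(C(=O)O)c(OC)c1 | target

Total step count: 8. Longest linear sequence: 7 (steps 1, 2, 3, 4, 6, 7, 8). Step 5 is the single step of the ring B branch.

Steps most likely to fail

**Step 6.**
- Risk: acyl transfer from the doubly ortho-substituted acyl chloride may be slow. Site selectivity between the two phenolic oxygens may also erode, leading to double acylation.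
- Fallback: the two phenols are differentiated before ring union, so that ring B offers a single hydroxyl and can be used as a fully formed phenoxide.
- The fallback sets out from 11. Allyl bromide (1.0 equiv) and K2CO3 in DMF at rt should alkylate only the free 4-OH to give 2-hydroxy-4-(prop-2-en-1-yloxy)-6-propylbenzaldehyde F1.
- MeI/K2CO3 in DMF then gives 2-methoxy-4-(prop-2-en-1-yloxy)-6-propylbenzaldehyde F2.
- Allyl transfer with Pd(PPh3)4 (cat.) and K2CO3 in MeOH releases 4-hydroxy-2-methoxy-6-propylbenzaldehyde F3.
- The sodium phenoxide of F3 (NaH, THF, 0 °C) is acylated with 12. The fallback comes back to the route at 14, which also makes step 7 unnecessary.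

**Step 2.**
- Risk: the freshly formed electron-rich ring may be brominated further. Bromide-induced demethylation of the ester followed by decarboxylation may set in during the hot HBr-loss phase.
- Fallback: over-bromination is accepted on purpose and the halogens are removed afterwards.
- The fallback sets out from 4. Br2 (3 equiv) in AcOH at rt should aromatize and brominate exhaustively without heating to give methyl 3,5-dibromo-2,4-dihydroxy-6-pentylbenzoate F4.
- Hydrogenolytic debromination (H2, Pd/C, NaOAc, MeOH, rt) comes back to the route at 6.

**Step 8.**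
- Risk: hypochlorous acid that escapes the scavenger may chlorinate ring A. Addition of chlorite to the doubly ortho-flanked formyl group may also be sluggish.
- Fallback: the ring B carboxyl is installed at the acid oxidation level, so that no oxidation follows ring union and the last step becomes a hydrogenolysis.
- The fallback sets out from 9. Ortho-carboxylation with MeOMgOCO2Me in DMF at 120 °C and acidic work-up should give 2,4-dihydroxy-6-propylbenzoic acid F5.
- BnBr/KHCO3 in DMF alkylates only the carboxylate to give benzyl 2,4-dihydroxy-6-propylbenzoate F6, at which stage any regioisomeric carboxylation product is removed by chromatography.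
- Acylation of the unchelated 4-OH with 12 (Et3N, DMAP cat., CH2Cl2) gives benzyl 4-[(2,4-dimethoxy-6-pentylbenzoyl)oxy]-2-hydroxy-6-propylbenzoate F7.
- MeI/K2CO3 in DMF gives benzyl 4-[(2,4-dimethoxy-6-pentylbenzoyl)oxy]-2-methoxy-6-propylbenzoate F8.
- Hydrogenolysis (H2, Pd/C, EtOAc, rt) comes back to the route at 15.

Further compounds
F1 | step 6 | 2-hydroxy-4-(prop-2-en-1-yloxy)-6-propylbenzaldehyde | CCCc1cc(OCC=C)cc(O)c1C=O
F2 | step 6 | 2-methoxy-4-(prop-2-en-1-yloxy)-6-propylbenzaldehyde | CCCc1cc(OCC=C)cc(OC)c1C=O
F3 | step 6 | 4-hydroxy-2-methoxy-6-propylbenzaldehyde | CCCc1cc(O)cc(OC)c1C=O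
F4 | step 2 | methyl 3,5-dibromo-2,4-dihydroxy-6-pentylbenzoate | CCCCCc1c(Br)c(O)c(Br)c(O)c1C(=O)OC
F5 | step 8 | 2,4-dihydroxy-6-propylbenzoic acid | CCCc1cc(O)cc(O)c1C(=O)O
F6 | step 8 | benzyl 2,4-dihydroxy-6-propylbenzoate | CCCc1cc(O)cc(O)c1C(=O)OCc1ccccc1
F7 | step 8 | benzyl 4-[(2,4-dimethoxy-6-pentylbenzoyl)oxy]-2-hydroxy-6-propylbenzoate | CCCCCc1cc(OC)cc(OC)c1C(=O)Oc1cc(CCC)c(C(=O)OCc2ccccc2)c(O)c1
F8 | step 8 | benzyl 4-[(2,4-dimethoxy-6-pentylbenzoyl)oxy]-2-methoxy-6-propylbenzoate | CCCCCc1cc(OC)cc(OC)c1C(=O)Oc1cc(CCC)c(C(=O)OCc2ccccc2)c(OC)c1
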